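**Plan**

- Locants used throughout: C1 = benzylic CH2; C2=C3(Me) = ring alkene; C4, C5 = ring CH2; C6 = CHBr; C7 = quaternary C(Me); C8, C9 = CH2; C10 = CHBr; C11 = C(Me)OH; C12, C13 = CH2; C14 = CH–O(ester); C15=C16 = isopropenyl.
- Cuts: lactone O–C14/acyl bond; C1–C2 (benzyl–alkenyl coupling); C9–C10 (alkyl–alkenyl coupling); C7–C8 and C7–CH3 (enolate alkylations); and, together, C3–C4 and C5–C6.
- Enabling feature: in the carbocycle C2–C7, C3 (sp2, methyl-bearing end of the tetrasubstituted alkene) and C6 (heteroatom-bearing) are 1,4-related and C2 can be a ketone. C3–C2–C7–C6 is therefore the carbon skeleton of a 3-oxyfuran with C3 and C6 as its α-carbons, the furan oxygen is a temporary C3–O–C6 bridge, and C4–C5 is a two-carbon dienophile (an acrylimide whose carbonyl is later excised).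
- Forward: furan cycloaddition builds the carbocycle as a 7-oxabicyclo[2.2.1]heptanone; the bridge steers two exo alkylations at C7; SmI2 cuts C3–O (C2 ketone → enol triflate → C2=C3) and leaves C6–OH (→ Br with inversion); then side chain (C9–C10), arene (C1–C2), macrolactone (last ring), epoxide → bromohydrin.
- Stereochemistry: bridgeheads C3/C6 by catalyst-controlled cycloaddition; C7 and then C6–Br relayed from them through the bicycle; C14 by CBS reduction; C10/C11 by Shi epoxidation and invertive bromide opening.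

Key step: step 3

Remark: the ring carbon α to the ketone (C3; ring locant 6 in the names of 12–16, 24, 25) is an epimeric centre of no consequence, written without descriptor, because it becomes sp2 in step 18; compounds 1–3 are racemic, their only stereocentre being destroyed in step 2.

**Route**

Step 1
Reactants: 1 2-methyloxolan-3-one
Product: 3 2-methylfuran-3(2H)-one, via silyl enol ether 2 (not isolated)
Conditions: LiN(i-Pr)2, Me3SiCl, THF, −78 °C; then Pd(OAc)2 (10 mol %), O2 (1 atm), DMSO, 25 °C
Reagents that add atoms: none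
Why: Kinetic deprotonation at the unhindered ring CH2 next to the carbonyl gives the 3,4-enol silane, and Saegusa–Ito dehydrogenation (palladium enolate, β-hydride loss) should deliver the vinylogous ester.

Step 2
Reactants: 3 2-methylfuran-3(2H)-one
Product: 4 tert-butyl(dimethyl)[(2-methylfuran-3-yl)oxy]silane
Conditions: t-BuMe2SiOTf, Et3N, CH2Cl2, 0 °C
Reagents that add atoms: tert-butyldimethylsilyl trifluoromethanesulfonate, CC(C)(C)[Si](C)(C)OS(=O)(=O)C(F)(F)F
Why: Soft enolisation and O-silylation are driven by aromatisation to the 3-silyloxyfuran, an electron-rich cyclic diene whose methyl-bearing and unsubstituted α-carbons are the future C3 and C6.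

Step 3
Reactants: 4 tert-butyl(dimethyl)[(2-methylfuran-3-yl)oxy]silane; 5 3-(prop-2-enoyl)-1,3-oxazolidin-2-one
Product: 6 3-{[(1S,4S,5S)-2-{[tert-butyl(dimethyl)silyl]oxy}-1-methyl-7-oxabicyclo[2.2.1]hept-2-en-5-yl]carbonyl}-1,3-oxazolidin-2-one (endo adduct)
Conditions: [Cu((S,S)-t-Bu-box)](SbF6)2 (10 mol %), CH2Cl2, 4 Å MS, −78 °C; endo adduct isolated by chromatography
Reagents that add atoms: none
Why: Normal-electron-demand Diels–Alder cycloaddition ([4π+2π], concerted but asynchronous, the C3–C4 bond leading) between the furan diene C3=C2–C7=C6, held s-cis by its ring oxygen, and the acrylimide chelated in its s-cis form to the divalent copper bis(oxazoline) complex; the closest known reaction is the cycloaddition of furan itself with this imide under the same catalyst. Both σ-bonds (C3–C4 and C5–C6) form suprafacially on each partner in one event, which closes the six-membered carbocycle C2–C3–C4–C5–C6–C7 and, because the termini are already joined by oxygen, the 7-oxabicyclo[2.2.1]heptene (a cycloaddition, so no exo/endo-tet/trig classification applies). The bridgehead stereocentres C3 and C6 arise together from the furan face that is attacked, which is fixed by the ligand-shielded α-face of the imide combined with endo approach; C5 is set by the same imide face and is deleted in step 5. Regioselectivity is needed and follows from the 2-silyloxydiene polarisation: C3, next to the silyloxy carbon, is the most nucleophilic terminus and bonds to the imide β-carbon. Endo selectivity is kinetic and should be kept at −78 °C where cycloreversion is frozen; since an exo or regioisomeric adduct would give the antipodal bridgeheads once the acyl group is removed, only pure endo 6 is carried on. The (S,S)-ligand is chosen by analogy with the furan and cyclopentadiene cases, in which it gives the (S)-configured acyl-bearing carbon.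

Step 4
Reactants: 6 the endo imide adduct
Product: 8 (1S,2S,4S)-4-methyl-5-oxo-7-oxabicyclo[2.2.1]heptane-2-carboxylic acid, via enol ether acid 7 (not isolated)
Conditions: LiOH, H2O2, THF/H2O, 0 °C; Na2SO3; then 1 M HCl, THF, 25 °C
Reagents that add atoms: hydrogen peroxide, OO
Why: Hydroperoxide attacks the exocyclic imide carbonyl selectively (the peracid is reduced by sulfite) and dilute acid then hydrolyses the silyl enol ether to the C2 ketone; no stereocentre is touched, and the oxygen bridge survives because no enolate is held at C7.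

Step 5
Reactants: 8 the keto acid
Product: 9 (1S,4R)-1-methyl-7-oxabicyclo[2.2.1]heptan-2-one
Conditions: 9-mesityl-10-phenylacridinium tetrafluoroborate (5 mol %), PhSSPh (10 mol %), i-Pr2NEt (20 mol %), CF3CH2OH, 450 nm LED, 25 °C
Reagents that add atoms: none
Why: Photoredox hydrodecarboxylation (carboxylate oxidation, loss of CO2, hydrogen-atom transfer from thiophenol to the C5 radical) erases the dienophile's activating group so that C4–C5 is the plain ethano unit; a radical at C5, unlike a carbanion, does not expel the β-oxygen bridge.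

Step 6
Reactants: 9 (1S,4R)-1-methyl-7-oxabicyclo[2.2.1]heptan-2-one
Product: 10 (1S,3R,4R)-1,3-dimethyl-7-oxabicyclo[2.2.1]heptan-2-one (methyl exo)
Conditions: LiN(i-Pr)2, THF, −78 °C; MeI, −78 to −40 °C
Reagents that add atoms: iodomethane, CI
Why: Only C7 can enolise (C3 is a fully substituted bridgehead), and the lithium enolate should be methylated on the exo face, syn to the oxygen bridge, as is usual for 7-oxanorbornan-2-ones; at low temperature the C6–O bond, nearly orthogonal to the enolate π-system, is not eliminated.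

Step 7
Reactants: 10 the exo-methyl ketone
Product: 11 (1S,3R,4R)-1,3-dimethyl-3-(prop-2-en-1-yl)-7-oxabicyclo[2.2.1]heptan-2-one (allyl exo, methyl endo)
Conditions: LiN(i-Pr)2, THF, −78 to −30 °C; allyl bromide, DMPU
Reagents that add atoms: allyl bromide, C=CCBr
Why: The second enolate alkylation, again from the exo face, places the allyl group (C8, C9 and one carbon to be excised) syn to the oxygen bridge and pushes the methyl endo, so the C7 quaternary stereocentre is fixed relative to C6–O by the bicyclic frame and not by the small size difference between methyl and a primary alkyl group.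

Step 8
Reactants: 11 the allyl ketone
Product: 12 (2R,3R)-3-hydroxy-2,6-dimethyl-2-(prop-2-en-1-yl)cyclohexan-1-one (C6 epimers)
Conditions: SmI2 (2.5 equiv), THF/MeOH, −78 °C
Reagents that add atoms: none
Why: Reductive cleavage of the α-alkoxy ketone (ketyl, expulsion of the C3–O bond with release of bicyclic strain, second electron to the samarium enolate, protonation) opens the bridge at C3 only, so C6 keeps its oxygen cis to C8 and C2 becomes a ketone whose single enolisable position is C3.

Step 9
Reactants: 12 the hydroxy ketone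
Product: 13 (2S,3S)-3-bromo-2,6-dimethyl-2-(prop-2-en-1-yl)cyclohexan-1-one (C6 epimers)
Conditions: PPh3, CBr4, CH2Cl2, 0 to 40 °C
Reagents that add atoms: carbon tetrabromide, BrC(Br)(Br)Br
Why: Appel reaction: bromide displaces the alkoxyphosphonium group with inversion (SN2), turning the C6–OH that is cis to C8 into the C6–Br that is trans to C8 and cis to the C7 methyl as in the target; the electron-poor β-carbonyl group disfavours ionisation and 1,2-shift at this neopentylic centre.

Step 10
Reactants: 13 the bromo ketone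
Product: 15 (2S,3S)-3-bromo-2-(2-hydroxyethyl)-2,6-dimethylcyclohexan-1-one, via aldehyde 14 (not isolated)
Conditions: O3, CH2Cl2/MeOH, −78 °C; Me2S; then NaBH4, −78 to −20 °C
Reagents that add atoms: ozone, [O-][O+]=O
Why: Ozonolysis removes the terminal allyl carbon to leave the C8–C9 unit, and NaBH4 at low temperature should reduce the aldehyde but not the hindered α-quaternary ketone.

Step 11
Reactants: 15 the primary alcohol
Product: 16 (2S,3S)-3-bromo-2-(2-iodoethyl)-2,6-dimethylcyclohexan-1-one
Conditions: I2, PPh3, imidazole, CH2Cl2, 0 °C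
Reagents that add atoms: iodine, II
Why: Appel-type iodination (SN2 at the primary C9) gives the iodide needed for zinc insertion; the secondary neopentylic bromide and the ketone are inert.

Step 12
Reactants: 17 pent-4-ynoic acid
Product: 18 N-methoxy-N-methylpent-4-ynamide
Conditions: MeNHOMe·HCl, EDC·HCl, Et3N, CH2Cl2, 0 to 25 °C
Reagents that add atoms: N,O-dimethylhydroxylamine hydrochloride, CNOC.Cl
Why: Carbodiimide amide coupling gives the Weinreb amide, which accepts exactly one alkenyl nucleophile.

Step 13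
Reactants: 18 the Weinreb amide
Product: 19 2-methylhept-1-en-6-yn-3-one
Conditions: CH2=C(CH3)MgBr (2.2 equiv), THF, −20 to 0 °C; cold aq. NH4Cl
Reagents that add atoms: isopropenylmagnesium bromide, CC(=C)[Mg]Br
Why: Weinreb ketone synthesis: the chelated tetrahedral intermediate prevents over-addition (one equivalent of Grignard reagent is consumed by the alkyne C–H), giving the C14 ketone with C15/C16 in place.

Step 14
Reactants: 19 the enynone
Product: 20 (3S)-2-methylhept-1-en-6-yn-3-ol
Conditions: (R)-2-methyl-CBS-oxazaborolidine (15 mol %), catecholborane, toluene, −78 °C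
Reagents that add atoms: none
Why: Corey–Bakshi–Shibata reduction: with isopropenyl as the large group the (R)-oxazaborolidine should give the (S)-allylic alcohol (C14), and catecholborane at −78 °C does not hydroborate the alkyne or alkene.

Step 15
Reactants: 20 the (S)-alcohol
Product: 21 tert-butyl(dimethyl){[(3S)-2-methylhept-1-en-6-yn-3-yl]oxy}silane
Conditions: t-BuMe2SiCl, imidazole, DMF, 25 °C
Reagents that add atoms: tert-butyldimethylsilyl chloride, CC(C)(C)[Si](C)(C)Cl
Why: Standard silylation masks the C14 hydroxyl for the organometallic and strong-base steps that follow.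

Step 16
Reactants: 21 the silyl ether
Product: 23 tert-butyl{[(3S,6E)-7-iodo-2,6-dimethylhepta-1,6-dien-3-yl]oxy}dimethylsilane, via alkenylalane 22 (not isolated)
Conditions: Me3Al, Cp2ZrCl2 (20 mol %), CH2Cl2, 0 to 25 °C; then I2, THF, −30 °C
Reagents that add atoms: trimethylaluminium, C[Al](C)C; iodine, II
Why: Zirconium-catalysed carboalumination (Negishi) adds methyl and aluminium syn across the terminal alkyne with methyl on the internal carbon, and iodinolysis with retention gives the (E)-iodoalkene (C10=C11 with its methyl); the 1,1-disubstituted alkene does not react.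

Step 17
Reactants: 16 the iodide; 23 the (E)-iodoalkene
Product: 25 (2S,3S)-3-bromo-2-[(3E,7S)-7-{[tert-butyl(dimethyl)silyl]oxy}-4,8-dimethylnona-3,8-dien-1-yl]-2,6-dimethylcyclohexan-1-one, via alkylzinc iodide 24 (not isolated)
Conditions: Zn dust, LiCl, THF, 25 °C; then 23, PdCl2(dppf) (5 mol %), THF, 40 °C
Reagents that add atoms: none
Why: Zinc inserts into the primary C9–I bond (ketone and secondary bromide tolerated), and Negishi sp3–sp2 coupling forms C9–C10 with retention of the E geometry.

Step 18
Reactants: 25 the coupled ketone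
Product: 26 (5S,6S)-5-bromo-6-[(3E,7S)-7-{[tert-butyl(dimethyl)silyl]oxy}-4,8-dimethylnona-3,8-dien-1-yl]-2,6-dimethylcyclohex-1-en-1-yl trifluoromethanesulfonate
Conditions: KN(SiMe3)2, THF, −78 °C; PhNTf2, −78 to 0 °C
Reagents that add atoms: N-phenylbis(trifluoromethanesulfonimide), O=S(=O)(N(c1ccccc1)S(=O)(=O)C(F)(F)F)C(F)(F)F
Why: C3–H is the only enolisable hydrogen (C7 is quaternary), so enolate O-triflation gives the tetrasubstituted enol triflate regiospecifically, fixing the position of the future C2=C3 alkene and removing the epimeric C3 centre.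

Step 19
Reactants: 26 the enol triflate
Product: 27 (5S,6S)-5-bromo-6-{2-[(2S,3S)-3-[(3S)-3-{[tert-butyl(dimethyl)silyl]oxy}-4-methylpent-4-en-1-yl]-3-methyloxiran-2-yl]ethyl}-2,6-dimethylcyclohex-1-en-1-yl trifluoromethanesulfonate
Conditions: 1,2:4,5-di-O-isopropylidene-β-L-erythro-2,3-hexodiulo-2,6-pyranose (30 mol %), Oxone, K2CO3, n-Bu4NHSO4, MeCN/CH2(OMe)2/aq. buffer (pH 10.5), 0 °C
Reagents that add atoms: potassium peroxymonosulfate (Oxone), [K+].[O-]S(=O)(=O)OO
Why: Shi epoxidation: the chiral dioxirane epoxidises the electron-rich E-trisubstituted C10=C11 alkene through a spiro transition state, the L-series ketone giving the (10S,11S)-epoxide, while the electron-poor enol triflate and the 1,1-disubstituted alkene are left alone.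

Step 20
Reactants: 28 methyl 4-hydroxy-3-methylbenzoate
Product: 29 methyl 4-(methoxymethoxy)-3-methylbenzoate
Conditions: MeOCH2Cl, i-Pr2NEt, CH2Cl2, 0 to 25 °C
Reagents that add atoms: chloromethyl methyl ether, COCCl
Why: O-alkylation of the phenol gives a methoxymethyl ether that survives organozinc, fluoride and acylation conditions.

Step 21
Reactants: 29 the methyl ester
Product: 30 2-(trimethylsilyl)ethyl 4-(methoxymethoxy)-3-methylbenzoate
Conditions: Me3SiCH2CH2OH, Ti(OiPr)4 (10 mol %), toluene, 110 °C, MeOH distilled off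
Reagents that add atoms: 2-(trimethylsilyl)ethanol, C[Si](C)(C)CCO
Why: Titanate-catalysed transesterification installs an ester that fluoride can cleave later without hydroxide.

Step 22
Reactants: 30 the silylethyl ester
Product: 31 2-(trimethylsilyl)ethyl 3-(bromomethyl)-4-(methoxymethoxy)benzoate
Conditions: NBS, AIBN (5 mol %), PhCF3, 80 °C
Reagents that add atoms: N-bromosuccinimide, O=C1CCC(=O)N1Br
Why: Wohl–Ziegler radical bromination at the only benzylic position gives the precursor of the C1 nucleophile.

Step 23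
Reactants: 31 the benzyl bromide; 27 the epoxy enol triflate
Product: 33 2-(trimethylsilyl)ethyl 3-{[(5S,6S)-5-bromo-6-{2-[(2S,3S)-3-[(3S)-3-{[tert-butyl(dimethyl)silyl]oxy}-4-methylpent-4-en-1-yl]-3-methyloxiran-2-yl]ethyl}-2,6-dimethylcyclohex-1-en-1-yl]methyl}-4-(methoxymethoxy)benzoate, via benzylzinc bromide 32 (not isolated)
Conditions: Zn dust, LiCl, THF, 0 to 25 °C; then 27, Pd2(dba)3 (2.5 mol %), SPhos (10 mol %), THF, 50 °C
Reagents that add atoms: none
Why: Negishi coupling of the benzylzinc reagent with the hindered enol triflate (2,6,6-trisubstituted cyclohexenyl triflates couple with a bulky biarylphosphine on zerovalent palladium) forms C1–C2 and with it the tetrasubstituted C2=C3 alkene; the organozinc in THF should not open the epoxide or touch the esters and the secondary bromide.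

Step 24
Reactants: 33 the coupled ester
Product: 34 3-{[(5S,6S)-5-bromo-6-{2-[(2S,3S)-3-[(3S)-3-hydroxy-4-methylpent-4-en-1-yl]-3-methyloxiran-2-yl]ethyl}-2,6-dimethylcyclohex-1-en-1-yl]methyl}-4-(methoxymethoxy)benzoic acid
Conditions: n-Bu4NF, THF, 0 to 25 °C; aq. NaHSO4 work-up
Reagents that add atoms: none
Why: Fluoride cleaves the 2-(trimethylsilyl)ethyl ester by β-elimination and the C14 silyl ether in one operation, exposing acid and alcohol while the aryl methoxymethyl ether, epoxide and bromide stay.

Step 25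
Reactants: 34 the seco acid
Product: 35 (6S,7S,10S,11S,14S)-macrolactone: the 15-membered lactone of 34 closed between the benzoate carbonyl and O–C14, carrying the C10/C11 trans-epoxide and the aryl methoxymethyl ether
Conditions: 2-methyl-6-nitrobenzoic anhydride, DMAP, Et3N, toluene (1 mM, slow addition), 25 °C
Reagents that add atoms: none
Why: Shiina macrolactonisation through the mixed anhydride and acylpyridinium ion acylates the C14 hydroxyl, the only free one (C11–O is locked in the epoxide and the phenol is protected), with retention at C14; high dilution suppresses oligomerisation.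

Step 26
Reactants: 35 the epoxy macrolactone
Product: 36 O-methoxymethyl ether of the target, (6S,7S,10R,11S,14S)
Conditions: Li2NiBr4, THF, 0 to 25 °C; pH 7 buffer
Reagents that add atoms: dilithium tetrabromonickelate, [Li+].[Li+].Br[Ni-2](Br)(Br)Br
Why: Soft nucleophilic bromide opens the trisubstituted epoxide by SN2 at the less substituted C10 with inversion, giving the (10R)-bromide and the tertiary (11S)-alcohol, i.e. the anti bromohydrin of the E-alkene.

Step 27
Reactants: 36 the protected bromohydrin
Product: 37 CNP0305154.1, the (6S,7S,10R,11S,14S) target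
Conditions: ZnBr2, n-PrSH, CH2Cl2, 0 °C
Reagents that add atoms: none
Why: Lewis-acid activation with thiol capture cleaves the aryl methoxymethyl acetal under non-basic conditions, so the bromohydrin is not closed back to the epoxide and the lactone, bromides and alkenes are untouched.

**Compound list**

1 | 2-methyloxolan-3-one (racemic) | CC1OCCC1=O | starting material
2 | trimethyl[(2-methyl-2,5-dihydrofuran-3-yl)oxy]silane | CC1OCC=C1O[Si](C)(C)C | intermediate (not isolated)
3 | 2-methylfuran-3(2H)-one (racemic) | CC1OC=CC1=O | intermediate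
4 | tert-butyl(dimethyl)[(2-methylfuran-3-yl)oxy]silane | Cc1occc1O[Si](C)(C)C(C)(C)C | intermediate
5 | 3-(prop-2-enoyl)-1,3-oxazolidin-2-one | C=CC(=O)N1CCOC1=O | starting material
6 | 3-{[(1S,4S,5S)-2-{[tert-butyl(dimethyl)silyl]oxy}-1-methyl-7-oxabicyclo[2.2.1]hept-2-en-5-yl]carbonyl}-1,3-oxazolidin-2-one (endo) | C1=C(O[Si](C)(C)C(C)(C)C)[C@]2(C)C[C@H](C(=O)N3CCOC3=O)[C@H]1O2 | intermediate
7 | (1S,4S,5S)-2-{[tert-butyl(dimethyl)silyl]oxy}-1-methyl-7-oxabicyclo[2.2.1]hept-2-ene-5-carboxylic acid | C1=C(O[Si](C)(C)C(C)(C)C)[C@]2(C)C[C@H](C(O)=O)[C@H]1O2 | intermediate (not isolated)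
8 | (1S,2S,4S)-4-methyl-5-oxo-7-oxabicyclo[2.2.1]heptane-2-carboxylic acid | C1C(=O)[C@]2(C)C[C@H](C(O)=O)[C@H]1O2 | intermediate
9 | (1S,4R)-1-methyl-7-oxabicyclo[2.2.1]heptan-2-one | C1C(=O)[C@]2(C)CC[C@H]1O2 | intermediate
10 | (1S,3R,4R)-1,3-dimethyl-7-oxabicyclo[2.2.1]heptan-2-one | C[C@H]1C(=O)[C@]2(C)CC[C@H]1O2 | intermediate
11 | (1S,3R,4R)-1,3-dimethyl-3-(prop-2-en-1-yl)-7-oxabicyclo[2.2.1]heptan-2-one | C=CC[C@@]1(C)C(=O)[C@]2(C)CC[C@H]1O2 | intermediate
12 | (2R,3R)-3-hydroxy-2,6-dimethyl-2-(prop-2-en-1-yl)cyclohexan-1-one (C6 epimers) | C=CC[C@@]1(C)C(=O)C(C)CC[C@H]1O | intermediate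
13 | (2S,3S)-3-bromo-2,6-dimethyl-2-(prop-2-en-1-yl)cyclohexan-1-one (C6 epimers) | C=CC[C@@]1(C)C(=O)C(C)CC[C@@H]1Br | intermediate
14 | 2-[(1S,6S)-6-bromo-1,3-dimethyl-2-oxocyclohexyl]acetaldehyde | O=CC[C@@]1(C)C(=O)C(C)CC[C@@H]1Br | intermediate (not isolated)
15 | (2S,3S)-3-bromo-2-(2-hydroxyethyl)-2,6-dimethylcyclohexan-1-one | OCC[C@@]1(C)C(=O)C(C)CC[C@@H]1Br | intermediate
16 | (2S,3S)-3-bromo-2-(2-iodoethyl)-2,6-dimethylcyclohexan-1-one | ICC[C@@]1(C)C(=O)C(C)CC[C@@H]1Br | intermediate
17 | pent-4-ynoic acid | C#CCCC(=O)O | starting material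
18 | N-methoxy-N-methylpent-4-ynamide | C#CCCC(=O)N(C)OC | intermediate
19 | 2-methylhept-1-en-6-yn-3-one | C=C(C)C(=O)CCC#C | intermediate
20 | (3S)-2-methylhept-1-en-6-yn-3-ol | C=C(C)[C@@H](O)CCC#C | intermediate
21 | tert-butyl(dimethyl){[(3S)-2-methylhept-1-en-6-yn-3-yl]oxy}silane | C=C(C)[C@@H](O[Si](C)(C)C(C)(C)C)CCC#C | intermediate
22 | [(1E,5S)-5-{[tert-butyl(dimethyl)silyl]oxy}-2,6-dimethylhepta-1,6-dien-1-yl]dimethylalumane | C=C(C)[C@@H](O[Si](C)(C)C(C)(C)C)CC/C(C)=C/[Al](C)C | intermediate (not isolated)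
23 | tert-butyl{[(3S,6E)-7-iodo-2,6-dimethylhepta-1,6-dien-3-yl]oxy}dimethylsilane | C=C(C)[C@@H](O[Si](C)(C)C(C)(C)C)CC/C(C)=C/I | intermediate
24 | {2-[(1S,6S)-6-bromo-1,3-dimethyl-2-oxocyclohexyl]ethyl}(iodo)zinc | I[Zn]CC[C@@]1(C)C(=O)C(C)CC[C@@H]1Br | intermediate (not isolated)
25 | (2S,3S)-3-bromo-2-[(3E,7S)-7-{[tert-butyl(dimethyl)silyl]oxy}-4,8-dimethylnona-3,8-dien-1-yl]-2,6-dimethylcyclohexan-1-one | C=C(C)[C@@H](O[Si](C)(C)C(C)(C)C)CC/C(C)=C/CC[C@@]1(C)C(=O)C(C)CC[C@@H]1Br | intermediate
26 | (5S,6S)-5-bromo-6-[(3E,7S)-7-{[tert-butyl(dimethyl)silyl]oxy}-4,8-dimethylnona-3,8-dien-1-yl]-2,6-dimethylcyclohex-1-en-1-yl trifluoromethanesulfonate | C=C(C)[C@@H](O[Si](C)(C)C(C)(C)C)CC/C(C)=C/CC[C@@]1(C)C(OS(=O)(=O)C(F)(F)F)=C(C)CC[C@@H]1Br | intermediate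
27 | (5S,6S)-5-bromo-6-{2-[(2S,3S)-3-[(3S)-3-{[tert-butyl(dimethyl)silyl]oxy}-4-methylpent-4-en-1-yl]-3-methyloxiran-2-yl]ethyl}-2,6-dimethylcyclohex-1-en-1-yl trifluoromethanesulfonate | C=C(C)[C@@H](O[Si](C)(C)C(C)(C)C)CC[C@]2(C)O[C@H]2CC[C@@]1(C)C(OS(=O)(=O)C(F)(F)F)=C(C)CC[C@@H]1Br | intermediate
28 | methyl 4-hydroxy-3-methylbenzoate | COC(=O)c1ccc(O)c(C)c1 | starting material
29 | methyl 4-(methoxymethoxy)-3-methylbenzoate | COCOc1ccc(cc1C)C(=O)OC | intermediate
30 | 2-(trimethylsilyl)ethyl 4-(methoxymethoxy)-3-methylbenzoate | COCOc1ccc(cc1C)C(=O)OCC[Si](C)(C)C | intermediate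
31 | 2-(trimethylsilyl)ethyl 3-(bromomethyl)-4-(methoxymethoxy)benzoate | COCOc1ccc(cc1CBr)C(=O)OCC[Si](C)(C)C | intermediate
32 | {[2-(methoxymethoxy)-5-{[2-(trimethylsilyl)ethoxy]carbonyl}phenyl]methyl}zinc bromide | COCOc1ccc(cc1C[Zn]Br)C(=O)OCC[Si](C)(C)C | intermediate (not isolated)
33 | 2-(trimethylsilyl)ethyl 3-{[(5S,6S)-5-bromo-6-{2-[(2S,3S)-3-[(3S)-3-{[tert-butyl(dimethyl)silyl]oxy}-4-methylpent-4-en-1-yl]-3-methyloxiran-2-yl]ethyl}-2,6-dimethylcyclohex-1-en-1-yl]methyl}-4-(methoxymethoxy)benzoate | C=C(C)[C@@H](O[Si](C)(C)C(C)(C)C)CC[C@]2(C)O[C@H]2CC[C@@]1(C)C(Cc3cc(ccc3OCOC)C(=O)OCC[Si](C)(C)C)=C(C)CC[C@@H]1Br | intermediate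
34 | 3-{[(5S,6S)-5-bromo-6-{2-[(2S,3S)-3-[(3S)-3-hydroxy-4-methylpent-4-en-1-yl]-3-methyloxiran-2-yl]ethyl}-2,6-dimethylcyclohex-1-en-1-yl]methyl}-4-(methoxymethoxy)benzoic acid | C=C(C)[C@@H](O)CC[C@]2(C)O[C@H]2CC[C@@]1(C)C(Cc3cc(ccc3OCOC)C(O)=O)=C(C)CC[C@@H]1Br | intermediate
35 | (6S,7S,10S,11S,14S)-macrolactone with C10/C11 trans-epoxide and aryl methoxymethyl ether | C=C(C)[C@@H]1CC[C@]3(C)O[C@H]3CC[C@@]2(C)C(=C(C)CC[C@@H]2Br)Cc2cc(ccc2OCOC)C(=O)O1 | intermediate
36 | O-methoxymethyl ether of the target, (6S,7S,10R,11S,14S) | C=C(C)[C@@H]1CC[C@](C)(O)[C@H](Br)CC[C@@]2(C)C(=C(C)CC[C@@H]2Br)Cc2cc(ccc2OCOC)C(=O)O1 | intermediate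
37 | CNP0305154.1, (6S,7S,10R,11S,14S) | C=C(C)[C@@H]1CC[C@](C)(O)[C@H](Br)CC[C@@]2(C)C(=C(C)CC[C@@H]2Br)Cc2cc(ccc2O)C(=O)O1 | target

**Count and risks**

Total steps: 27. Longest linear sequence: 19 (steps 1–11, 17–19, 23–27).

Steps most likely to fail:

1. Step 3. Facial, endo/exo or regiochemical control under the chiral catalyst may be incomplete, or the silyl group may transfer to give open-chain conjugate adducts; each minor cycloaddition mode leads to the antipodal bridgeheads after decarboxylation, so the enantiomeric purity of 9 would erode. Fallback (covalent auxiliary in place of catalyst control, so that every unwanted isomer is a separable diastereomer): from 4, cycloaddition with (4R)-4-benzyl-3-(prop-2-enoyl)-1,3-oxazolidin-2-one promoted by Et2AlCl in CH2Cl2 at −78 °C should give the auxiliary-bearing endo adduct F1, which is purified to a single diastereomer; LiOH/H2O2 and then dilute HCl, as in step 4, release the auxiliary and return the route at 8.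

2. Step 9. Backside attack at the neopentylic C6 may lose to elimination toward C5 or to a 1,2-shift from the oxyphosphonium intermediate. Fallback (activation and substitution separated, with a naked halide in a non-ionising medium): from 12, Tf2O and 2,6-di-tert-butyl-4-methylpyridine in CH2Cl2 at −78 °C should give the secondary triflate F2, which is displaced with inversion by n-Bu4NBr in toluene at −20 to 25 °C to return at 13.

3. Step 23. Transmetallation to the hindered tetrasubstituted alkenyl–palladium species may be slow, with benzyl homocoupling and zinc-salt-induced opening of the epoxide competing. Fallback (polarity of the two partners reversed, no organozinc): from 27, Miyaura borylation (B2pin2, PdCl2(dppf), KOPh, toluene, 50 °C) should give the alkenyl pinacol boronate F3, and Suzuki–Miyaura coupling of it with benzyl bromide 31 (Pd(PPh3)4, K3PO4, THF/H2O, 50 °C) returns at 33.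

**Further compounds**

F1 | step 3 | (4R)-4-benzyl-3-{[(1S,4S,5S)-2-{[tert-butyl(dimethyl)silyl]oxy}-1-methyl-7-oxabicyclo[2.2.1]hept-2-en-5-yl]carbonyl}-1,3-oxazolidin-2-one | C1=C(O[Si](C)(C)C(C)(C)C)[C@]2(C)C[C@H](C(=O)N3[C@H](Cc4ccccc4)COC3=O)[C@H]1O2
F2 | step 9 | (1R,2R)-2,4-dimethyl-3-oxo-2-(prop-2-en-1-yl)cyclohexyl trifluoromethanesulfonate | C=CC[C@@]1(C)C(=O)C(C)CC[C@H]1OS(=O)(=O)C(F)(F)F
F3 | step 23 | 2-[(5S,6S)-5-bromo-6-{2-[(2S,3S)-3-[(3S)-3-{[tert-butyl(dimethyl)silyl]oxy}-4-methylpent-4-en-1-yl]-3-methyloxiran-2-yl]ethyl}-2,6-dimethylcyclohex-1-en-1-yl]-4,4,5,5-tetramethyl-1,3,2-dioxaborolane | C=C(C)[C@@H](O[Si](C)(C)C(C)(C)C)CC[C@]2(C)O[C@H]2CC[C@@]1(C)C(B3OC(C)(C)C(C)(C)O3)=C(C)CC[C@@H]1Br
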